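## The problem

Target 38 is a normal labdane (labdane numbering throughout; β is the face of the C10 methyl C20, α the opposite face). It is a trans-fused decalin (rings A and B) with a gem-dimethyl C4, an equatorial 2α-hydroxyl, a trisubstituted C7=C8 alkene bearing C17, and a β-oriented chain at C9 whose C13 methyl centre is S and whose C15 oxygen carries a (Z)-p-coumarate. Four of the five stereocentres sit on the decalin. C5 and the quaternary C10 are adjacent ring-fusion carbons and must be trans. C9 is next to C10 and can be set under its control once the ring is rigid. C2 is shielded on the β face by the axial C19 and C20 methyls, so a reagent reaching a ring A alkene from the α face gives the 2α-alcohol. C13 is insulated from the ring by two methylenes, cannot be controlled by any ring centre and has to be bought. The C7=C8 alkene must be placed regiospecifically beside a C9–H centre without drifting to C8=C9. The (Z)-p-coumarate does not survive light, base (through the phenoxide), hydride, organometallics or dissolving metal, so it is built last; on the way, β-silyloxy ketones in ring B are base-sensitive. The enabling feature is that C5 and C10 are the β- and α-carbons of C9: with a ketone at C9, ring B is a 2-methylcyclohex-2-enone in which C5 can take the C4 arm as a nucleophile and C10 the C1 arm as an electrophile, while a C7 oxygen, needed later for the alkene, comes from carvone with the configuration that steers both additions.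

## Retrosynthesis

**Coumarate.** Target 38 is traced to its bis-silyl ether 37. In 37 the coumarate Cα=Cβ bond is cut to give phosphonoacetate 35 and aldehyde 36, and the ester C–O bond of 35 is cut to give alcohol 33 and acid 34. Esterifying with a preformed Z acid would require making and activating a geometrically labile acid; here the Z geometry arises kinetically in the last C–C bond formation. The precursor 33 is a mono-protected diol with no sensitive group.

**C7=C8 alkene.** Alkene 32 (the silyl ether of 33) is traced to enol triflate 31 and on to enone 29 (C7 ketone, C8=C9). Dehydration of a C7 alcohol would give mixtures of alkene positions. Reduction of 29 fixes C9–H and delivers a regiodefined C7–C8 enolate in one operation. The forward step must protonate C9 from the α face and trap the enolate on oxygen.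

**C9–C11 bond.** Enone 29 is cut at C9–C11 into vinylogous ester 26 and the alkyllithium from iodide 5. A conjugate addition at C9 would enter axially from the α face and give the wrong C9 epimer. Carbonyl addition erases C9 and lets the next step reset it. Iodide 5 comes through 4, 3 and 2 from half-ester 1, in which the two arms of 3-methylglutarate are already differentiated, so C13 is bought.

**Ring B oxidation pattern.** Vinylogous ester 26 comes from methyl dione 25, and 25 from dione 24 by cutting C8–C17. Dione 24 comes from diol 23, which is reached from 21 through 22 by protecting-group changes. No skeletal bond other than C8–C17 is involved; the C7 and C9 oxygens are already in place.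

**C2–O bond.** Diol 21 is traced to alkene 20 by hydroboration. At this stage C2=C3 is the only alkene, so chemoselectivity is not an issue; regiochemistry and face selectivity are asked of the neopentyl C3 and the two axial methyls.

**Ring A.** Bicyclic ketone 20 is cut at C2=C3 to diene 19 (ring-closing metathesis). The vinyl group of 19 comes from the ester of 16 through diol 17 and keto aldehyde 18. Aldol or cationic closures would give the wrong ring size or an oxygen at C3. The two arms are trans-diequatorial on ring B, which suits closure to the trans-decalin.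

**Key disconnection.** Keto ester 16 is cut at C4–C5 and C1–C10 into enone 11, ketene silyl acetal 12 and allyl bromide 13. Both bonds and both ring-fusion centres form in one flask from an achiral nucleophile, an achiral electrophile and a single carvone-derived centre. A catalytic silyl-transferring Lewis acid is chosen over a stoichiometric titanium halide so that the silyl enol ether survives for the regiospecific alkylation.

**Enone.** Enone 11 comes from alcohol 10 and acetate 9, and 9 from (R)-carvone 6 by excision of the isopropenyl group with retention at carbon.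

## Roads not taken

**Alternative 1:** The cut is C7=C8, made by ring-closing metathesis of triene A2 to the labda-1,7-diene silyl ether A1. Ring A would come from dimedone A3, with C5, C10 and C9 relayed by Claisen rearrangements. In the forward step the second-generation Grubbs catalyst joins the C5 allyl and C9 isopropenyl groups of A2 with loss of ethylene.
- Merits: the C7=C8 alkene with its methyl is created directly in the ring-closing event, with the full side chain already attached. This is clearly better than the chosen plan's seven steps (15 to 21) for the same result in ring B.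
- Weak points: A3 is achiral, so absolute configuration needs an asymmetric step whose sense must then pass through sigmatropic relays to three contiguous centres, one quaternary. C9 is exocyclic when it is set, so its relation to C10 rests on acyclic control. The C2 hydroxyl must later be delivered to the C1=C2 alkene of A1 in the presence of the C7=C8 alkene.
- Comparison: the chosen plan is longer in ring B, but it sets C5 and C10 by cyclic substrate control from a chiral-pool centre, sets C9 on a rigid decalin, and hydroborates when only one alkene is present.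

**Alternative 2:** The cuts are C5–C10 and C8–C9, made by an intramolecular Diels–Alder reaction of silyloxytriene A5 to cycloadduct A4. Heating A5 closes ring B as the cycloadduct and ring A as the tether ring.
- Merits: both rings and the centres C5, C10 and C9 form in one step, and the C7 oxygen arrives as a silyl enol ether one step from a triflate. For the core this is more step-economic than the chosen plan.
- Weak points: the dienophile is a β,β-disubstituted enoate that must form a quaternary centre, and the diene terminus C5 is neopentyl. Both slow the cycloaddition and call for temperatures at which a silyl dienol ether can isomerise. Trans fusion and endo or exo preference with a four-atom tether are not secured, and only the remote C2 silyloxy group sets the absolute sense. A4 carries C11 as an ester, so the chain with C13 still needs several steps. A5 needs three alkenes of defined geometry.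
- Comparison: the chosen plan gives up the single-step core for predictable stereocontrol and a side chain attached whole in one step.

**Alternative 3:** The cut is C3–C4, made by a proton-initiated cation–olefin closure of 6-allyl-6-methylcarvone A7 to the 2α-formyloxy decalenone A6. In formic acid the isopropenyl group gives the C4 cation, the allyl terminus attacks it and formate captures C2.
- Merits: from the same carvone 6 the decalin with its C2 oxygen, C17 and a ring B enone is reached in about three steps. This is far shorter than the nine steps from 11 to 21 of the chosen plan.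
- Weak points: a monosubstituted alkene must attack a tertiary cation and end in a secondary cation. Elimination, formate capture of the tertiary cation, hydride shift and isomerisation of the isopropenyl group are at least as likely. C2 rests on equatorial capture of a secondary cation. A6 has the enone the wrong way round (C9 ketone, C7=C8): after adding the chain to the neopentyl C9 carbonyl, the tertiary allylic oxygen must be removed with the alkene staying at C7=C8 and hydrogen entering at 9α, for which no reliable method exists.
- Comparison: the chosen plan is longer, but its ring B end game places C9–H and the alkene under control.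

Key step: step 8

Assumption: half-ester 1 and phosphonoacetic acid 34 are taken as purchased; 1 is the half-ester that pig liver esterase hydrolysis of dimethyl 3-methylglutarate (from 3-methylglutaric anhydride) is known to give, and 12 can also be made in one step from methyl isobutyrate.

## Route

Step 1
Reactants: 1 (R)-3-methylglutaric acid monomethyl ester
Product: 2 methyl (R)-5-hydroxy-3-methylpentanoate
Conditions: BH3·SMe2, THF, 0 °C → rt; MeOH quench
Reagents that add atoms: none
Why: Borane reduces a carboxylic acid much faster than an ester (chemoselective acid reduction), so only the acid arm becomes CH2OH; the stereocentre is untouched and the two arms are now different.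

Step 2
Reactants: 2 methyl (R)-5-hydroxy-3-methylpentanoate
Product: 3 methyl (R)-5-(tert-butyldimethylsilyloxy)-3-methylpentanoate
Conditions: TBSCl, imidazole, DMF, 0 °C → rt
Reagents that add atoms: tert-butyldimethylsilyl chloride, CC(C)(C)[Si](C)(C)Cl
Why: Standard silylation of a primary alcohol, carried out at once so that 2 cannot lactonise.

Step 3
Reactants: 3 methyl (R)-5-(tert-butyldimethylsilyloxy)-3-methylpentanoate
Product: 4 (S)-5-(tert-butyldimethylsilyloxy)-3-methylpentan-1-ol
Conditions: LiAlH4, Et2O, 0 °C
Reagents that add atoms: none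
Why: Hydride reduction of the ester to the primary alcohol; the primary silyl ether is stable at 0 °C and the descriptor changes only through priorities.

Step 4
Reactants: 4 (S)-5-(tert-butyldimethylsilyloxy)-3-methylpentan-1-ol
Product: 5 (R)-tert-butyl[(5-iodo-3-methylpentyl)oxy]dimethylsilane
Conditions: I2, PPh3, imidazole, CH2Cl2, 0 °C → rt
Reagents that add atoms: iodine, II
Why: Appel-type iodination of a primary alcohol; no stereocentre is involved and the primary iodide is what lithium–iodine exchange needs.

Step 5
Reactants: 6 (R)-carvone
Product: 9 (R)-5-acetoxy-2-methylcyclohex-2-enone, via methoxy hydroperoxide 7 (not isolated), via peroxyacetate 8 (not isolated)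
Conditions: O3, CH2Cl2/MeOH, −78 °C; then Ac2O, Et3N, DMAP (cat.), −78 °C → rt
Reagents that add atoms: ozone, [O-][O+]=O; methanol, CO
Why: Ozone cleaves the electron-rich isopropenyl alkene in preference to the enone and methanol traps the carbonyl oxide as 7; acetylation to 8 triggers the Criegee rearrangement, in which the ring carbon migrates to oxygen with retention, so acetoxy replaces isopropenyl at unchanged configuration.

Step 6
Reactants: 9 (R)-5-acetoxy-2-methylcyclohex-2-enone
Product: 10 (R)-5-hydroxy-2-methylcyclohex-2-enone
Conditions: K2CO3 (cat.), MeOH, 0 °C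
Reagents that add atoms: none
Why: Base-catalysed transesterification; it is kept cold and short because the β-hydroxy enone can eliminate and aromatise.

Step 7
Reactants: 10 (R)-5-hydroxy-2-methylcyclohex-2-enone
Product: 11 (R)-5-(tert-butyldimethylsilyloxy)-2-methylcyclohex-2-enone
Conditions: TBSCl, imidazole, DMF, rt
Reagents that add atoms: tert-butyldimethylsilyl chloride, CC(C)(C)[Si](C)(C)Cl
Why: Standard silylation of a secondary alcohol under weakly basic conditions that do not cause elimination.

Step 8
Reactants: 11 (R)-5-(tert-butyldimethylsilyloxy)-2-methylcyclohex-2-enone; 12 1-methoxy-2-methyl-1-(trimethylsilyloxy)propene; 13 allyl bromide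
Product: 16 methyl 2-[(1R,2S,5R)-2-allyl-5-(tert-butyldimethylsilyloxy)-2-methyl-3-oxocyclohexyl]-2-methylpropanoate (C9 ketone; C5β ester arm; C10β methyl and C10α allyl; C7α silyloxy), via trimethylsilyl enol ether 14 (not isolated), via lithium enolate 15 (not isolated)
Conditions: 12 (1.3 equiv), Ph3CSbCl6 (5 mol %), CH2Cl2, −78 °C; volatiles removed in vacuo; THF, MeLi (1.0 equiv), −30 → 0 °C; 13, DMPU, −78 → 0 °C
Reagents that add atoms: none
Why: The trityl cation activates enone 11 and the nucleophilic carbon of 12 adds to C5 through an open transition state, the silyl group passing to the enolate oxygen to give the C9=C10 silyl enol ether 14 and the C4–C5 bond (Mukaiyama–Michael addition under trityl-salt catalysis). After excess 12 is stripped, MeLi attacks silicon and releases lithium enolate 15 regiospecifically, and allyl bromide alkylates C10 to form the C1–C10 bond. The closest known reaction type is the three-component vicinal difunctionalisation of 2-methylcyclohexenones by conjugate addition and regiospecific enolate alkylation. No ring closes in this step. C5 is controlled by the carvone-derived C7 centre: the nucleophile adds axially to the half-chair enone on the face opposite the silyloxy group (1,3-trans). C10 is controlled by C5: the enolate is alkylated anti to the bulky CMe2CO2Me group, so the C1 and C4 arms end up trans as the trans-decalin requires. The step needs 1,4- over 1,2-addition (favoured by the tetrasubstituted ketene acetal), Si–O cleavage over attack on the ester (neopentyl and shielded; one equivalent of MeLi at low temperature), and no enolate equilibration toward C8, which would expel the C7 silyloxy group (lithium counter-ion, no proton source, reactive allylic halide).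

Step 9
Reactants: 16 ring B keto ester
Product: 17 2-allyl-3-(1-hydroxy-2-methylpropan-2-yl)-2-methyl-5-(tert-butyldimethylsilyloxy)cyclohexanol (C9 carbinol as epimer mixture; other centres as in 16)
Conditions: LiAlH4, THF, 0 °C → rt
Reagents that add atoms: none
Why: Hydride reduction of the hindered ester, which unavoidably also reduces the C9 ketone; the C9 carbinol configuration is irrelevant because C9 is re-oxidised.

Step 10
Reactants: 17 diol
Product: 18 2-[2-allyl-5-(tert-butyldimethylsilyloxy)-2-methyl-3-oxocyclohexyl]-2-methylpropanal (keto aldehyde; centres as in 16)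
Conditions: (COCl)2, DMSO, CH2Cl2, −78 °C; Et3N, −78 → 0 °C
Reagents that add atoms: none
Why: Swern oxidation activates both hydroxyls before base is added, so the keto aldehyde forms without the lactol and lactone that a stepwise oxidant would give from this 1,5-diol; the low temperature spares the β-silyloxy ketone.

Step 11
Reactants: 18 keto aldehyde
Product: 19 2-allyl-2-methyl-3-(2-methylbut-3-en-2-yl)-5-(tert-butyldimethylsilyloxy)cyclohexanone (diene ketone; centres as in 16)
Conditions: Ph3PCH3Br, KHMDS, THF, −78 → 0 °C
Reagents that add atoms: methyltriphenylphosphonium bromide, C[P+](c1ccccc1)(c1ccccc1)c1ccccc1.[Br-]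
Why: Wittig methylenation; the aldehyde reacts far faster than the ketone flanked by quaternary C10, and low temperature with only a slight excess of ylide limits enolisation toward C8.

Step 12
Reactants: 19 diene ketone
Product: 20 7α-(tert-butyldimethylsilyloxy)-4,4,10β-trimethyl-5α-decal-2-en-9-one (trans-fused; C2=C3 alkene)
Conditions: second-generation Grubbs catalyst (H2IMes)(PCy3)Cl2Ru=CHPh (5 mol %), CH2Cl2, 40 °C
Reagents that add atoms: none
Why: Ring-closing metathesis; the catalyst initiates at the unhindered allyl group and closes onto the neopentyl vinyl group, and because both arms are trans-diequatorial on ring B the six-membered ring A forms as the trans-decalin, driven by loss of ethylene.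

Step 13
Reactants: 20 bicyclic alkene ketone
Product: 21 7α-(tert-butyldimethylsilyloxy)-4,4,10β-trimethyl-5α-decalin-2α,9-diol (C9 epimer mixture)
Conditions: BH3·THF (excess), THF, 0 °C → rt; then NaOH, H2O2, H2O, 0 °C → rt
Reagents that add atoms: hydrogen peroxide, OO
Why: Hydroboration–oxidation; boron goes to C2 and not to the neopentyl C3, and from the α face because the axial C19 and C20 methyls shield the β face, so oxidation with retention gives the equatorial 2α-alcohol. Excess borane also reduces the C9 ketone, which is harmless.

Step 14
Reactants: 21 diol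
Product: 22 7α-(tert-butyldimethylsilyloxy)-2α-(triisopropylsilyloxy)-4,4,10β-trimethyl-5α-decalin-9-ol
Conditions: TIPSOTf (1.1 equiv), 2,6-lutidine, CH2Cl2, −78 °C
Reagents that add atoms: triisopropylsilyl triflate, CC(C)[Si](C(C)C)(C(C)C)OS(=O)(=O)C(F)(F)F
Why: The equatorial, unhindered C2 hydroxyl is silylated selectively; the C9 hydroxyl next to quaternary C10 does not react with the bulky silyl triflate at −78 °C. A silyl group without aryl rings is chosen because it must later survive dissolving metal.

Step 15
Reactants: 22 bis-silyl ether alcohol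
Product: 23 2α-(triisopropylsilyloxy)-4,4,10β-trimethyl-5α-decalin-7α,9-diol
Conditions: CSA (cat.), MeOH/CH2Cl2, 0 °C → rt
Reagents that add atoms: none
Why: Acid methanolysis cleaves a secondary tert-butyldimethylsilyl ether markedly faster than a secondary triisopropylsilyl ether.

Step 16
Reactants: 23 7,9-diol
Product: 24 2α-(triisopropylsilyloxy)-4,4,10β-trimethyl-5α-decalin-7,9-dione
Conditions: IBX, EtOAc, 75 °C
Reagents that add atoms: none
Why: IBX oxidises both secondary alcohols and is the reagent of choice for taking β-hydroxy ketones to β-diketones, because it leaves the active methylene of the product alone.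

Step 17
Reactants: 24 7,9-dione
Product: 25 2α-(triisopropylsilyloxy)-4,4,8,10β-tetramethyl-5α-decalin-7,9-dione (C8 enolisable)
Conditions: MeI, K2CO3, acetone, 50 °C
Reagents that add atoms: iodomethane, CI
Why: C-Alkylation of a cyclic 1,3-diketone enolate with a soft electrophile at the only doubly activated carbon, C8; this installs C17.

Step 18
Reactants: 25 8-methyl dione
Product: 26 7-methoxy-2α-(triisopropylsilyloxy)-4,4,8,10β-tetramethyl-5α-decal-7-en-9-one (vinylogous ester)
Conditions: HC(OMe)3, MeOH, CSA (cat.), rt
Reagents that add atoms: methanol, CO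
Why: Acid-catalysed enol etherification; methanol adds to the less hindered C7 carbonyl, and the isomer with the alkoxy group away from quaternary C10 is also the more stable one, so the ketone stays at C9 as the Stork–Danheiser sequence requires.

Step 19
Reactants: 26 vinylogous ester; 5 (R)-tert-butyl[(5-iodo-3-methylpentyl)oxy]dimethylsilane
Product: 29 (13S)-15-(tert-butyldimethylsilyloxy)-2α-(triisopropylsilyloxy)labd-8-en-7-one, via alkyllithium 27 (not isolated), via tertiary lithium alkoxide 28 (not isolated)
Conditions: 5, t-BuLi (2.1 equiv), Et2O/pentane, −78 °C; then 26, THF, −78 → 0 °C; then 1 M HCl, THF, 0 °C, brief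
Reagents that add atoms: water, O
Why: Lithium–iodine exchange gives primary alkyllithium 27, which adds 1,2 to the C9 carbonyl (C10 has no hydrogen to enolise); dilute acid then ionises the tertiary allylic carbinol of 28 and hydrolyses the enol ether with transposition (Stork–Danheiser sequence), giving the C7 ketone and the C8=C9 alkene. Organolithium additions to 3-alkoxy-2,6,6-trisubstituted cyclohexenones are the precedent, and the cold brief acid treatment keeps the primary silyl ether.

Step 20
Reactants: 29 enone
Product: 31 (13S)-15-(tert-butyldimethylsilyloxy)-2α-(triisopropylsilyloxy)labd-7-en-7-yl trifluoromethanesulfonate, via lithium enolate 30 (not isolated)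
Conditions: Li (2.2 equiv), t-BuOH (1.0 equiv), NH3(l)/THF, −78 °C; isoprene; NH3 removed; PhNTf2, THF, −78 → 0 °C
Reagents that add atoms: N-phenylbis(trifluoromethanesulfonimide), O=S(=O)(N(c1ccccc1)S(=O)(=O)C(F)(F)F)C(F)(F)F
Why: Dissolving-metal reduction of the enone protonates the β-carbon C9 axially from the α face, anti to the axial C20 methyl, which places the chain equatorial (9β) and hydrogen at 9α; the regiodefined C7–C8 enolate 30 is then trapped on oxygen (reduction–triflation).

Step 21
Reactants: 31 enol triflate
Product: 32 (13S)-15-(tert-butyldimethylsilyloxy)-2α-(triisopropylsilyloxy)labd-7-ene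
Conditions: Pd(OAc)2 (5 mol %), PPh3, HCO2H, Bu3N, DMF, 60 °C
Reagents that add atoms: none
Why: Palladium-catalysed formate reduction of an enol triflate (oxidative addition to zerovalent palladium, formate exchange, decarboxylation, reductive elimination) leaves the alkene exactly where the triflate was, at C7=C8, without touching C9.

Step 22
Reactants: 32 bis-silyl ether
Product: 33 (13S)-2α-(triisopropylsilyloxy)labd-7-en-15-ol
Conditions: PPTS, MeOH, rt
Reagents that add atoms: none
Why: A primary tert-butyldimethylsilyl ether is cleaved by mild acid far faster than a secondary triisopropylsilyl ether, and the acid is too weak to move the trisubstituted alkene.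

Step 23
Reactants: 33 primary alcohol; 34 bis(2,2,2-trifluoroethyl)phosphonoacetic acid
Product: 35 (13S)-2α-(triisopropylsilyloxy)labd-7-en-15-yl 2-[bis(2,2,2-trifluoroethoxy)phosphoryl]acetate
Conditions: DCC, DMAP (cat.), CH2Cl2, 0 °C → rt
Reagents that add atoms: none
Why: Steglich esterification of a primary alcohol; no stereochemistry is involved.

Step 24
Reactants: 35 phosphonoacetate; 36 4-(tert-butyldimethylsilyloxy)benzaldehyde
Product: 37 (13S)-2α-(triisopropylsilyloxy)labd-7-en-15-yl (Z)-3-[4-(tert-butyldimethylsilyloxy)phenyl]acrylate
Conditions: KHMDS, 18-crown-6, THF, −78 °C; then 36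
Reagents that add atoms: none
Why: Still–Gennari olefination; the electron-poor bis(trifluoroethyl) phosphonate with a dissociated potassium counter-ion eliminates faster than the adducts equilibrate, so the (Z)-cinnamate forms kinetically, and aryl aldehydes are favourable substrates.

Step 25
Reactants: 37 bis-silyl Z-coumarate
Product: 38 (13S)-labd-7-ene-2α,15-diol 15-[(Z)-p-coumarate] (CNP0301213.1)
Conditions: TBAF, AcOH, THF, 0 °C → rt, light excluded
Reagents that add atoms: none
Why: Fluoride cleaves the aryl silyl ether and the secondary triisopropylsilyl ether; acetic acid keeps the phenol protonated so that the Z-alkene cannot isomerise through the phenoxide.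

## Compound list

1 | (R)-3-methylglutaric acid monomethyl ester | COC(=O)C[C@H](C)CC(=O)O | starting material
2 | methyl (R)-5-hydroxy-3-methylpentanoate | COC(=O)C[C@H](C)CCO | intermediate
3 | methyl (R)-5-(tert-butyldimethylsilyloxy)-3-methylpentanoate | COC(=O)C[C@H](C)CCO[Si](C)(C)C(C)(C)C | intermediate
4 | (S)-5-(tert-butyldimethylsilyloxy)-3-methylpentan-1-ol | OCC[C@H](C)CCO[Si](C)(C)C(C)(C)C | intermediate
5 | (R)-tert-butyl[(5-iodo-3-methylpentyl)oxy]dimethylsilane | ICC[C@H](C)CCO[Si](C)(C)C(C)(C)C | intermediate
6 | (R)-carvone | CC1=CC[C@@H](C(C)=C)CC1=O | starting material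
7 | (5R)-5-(1-hydroperoxy-1-methoxyethyl)-2-methylcyclohex-2-enone (not isolated) | CC1=CC[C@@H](C(C)(OC)OO)CC1=O | intermediate
8 | peroxyacetate of 7 (not isolated) | CC1=CC[C@@H](C(C)(OC)OOC(C)=O)CC1=O | intermediate
9 | (R)-5-acetoxy-2-methylcyclohex-2-enone | CC1=CC[C@@H](OC(C)=O)CC1=O | intermediate
10 | (R)-5-hydroxy-2-methylcyclohex-2-enone | CC1=CC[C@@H](O)CC1=O | intermediate
11 | (R)-5-(tert-butyldimethylsilyloxy)-2-methylcyclohex-2-enone | CC1=CC[C@@H](O[Si](C)(C)C(C)(C)C)CC1=O | intermediate
12 | 1-methoxy-2-methyl-1-(trimethylsilyloxy)propene | COC(O[Si](C)(C)C)=C(C)C | starting material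
13 | allyl bromide | C=CCBr | starting material
14 | C9=C10 trimethylsilyl enol ether with C5β ester arm and C7α silyloxy (not isolated) | C[Si](C)(C)OC1=C(C)[C@H](C(C)(C)C(=O)OC)C[C@@H](O[Si](C)(C)C(C)(C)C)C1 | intermediate
15 | lithium enolate corresponding to 14 (not isolated) | [Li]OC1=C(C)[C@H](C(C)(C)C(=O)OC)C[C@@H](O[Si](C)(C)C(C)(C)C)C1 | intermediate
16 | methyl 2-[(1R,2S,5R)-2-allyl-5-(tert-butyldimethylsilyloxy)-2-methyl-3-oxocyclohexyl]-2-methylpropanoate | O=C1C[C@H](O[Si](C)(C)C(C)(C)C)C[C@@H](C(C)(C)C(=O)OC)[C@]1(C)CC=C | intermediate
17 | 2-allyl-3-(1-hydroxy-2-methylpropan-2-yl)-2-methyl-5-(tert-butyldimethylsilyloxy)cyclohexanol (C9 epimers) | OC1C[C@H](O[Si](C)(C)C(C)(C)C)C[C@@H](C(C)(C)CO)[C@]1(C)CC=C | intermediate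
18 | 2-[2-allyl-5-(tert-butyldimethylsilyloxy)-2-methyl-3-oxocyclohexyl]-2-methylpropanal | O=C1C[C@H](O[Si](C)(C)C(C)(C)C)C[C@@H](C(C)(C)C=O)[C@]1(C)CC=C | intermediate
19 | 2-allyl-2-methyl-3-(2-methylbut-3-en-2-yl)-5-(tert-butyldimethylsilyloxy)cyclohexanone | O=C1C[C@H](O[Si](C)(C)C(C)(C)C)C[C@@H](C(C)(C)C=C)[C@]1(C)CC=C | intermediate
20 | 7α-(tert-butyldimethylsilyloxy)-4,4,10β-trimethyl-5α-decal-2-en-9-one | O=C1C[C@H](O[Si](C)(C)C(C)(C)C)C[C@H]2C(C)(C)C=CC[C@]12C | intermediate
21 | 7α-(tert-butyldimethylsilyloxy)-4,4,10β-trimethyl-5α-decalin-2α,9-diol (C9 epimers) | OC1C[C@H](O[Si](C)(C)C(C)(C)C)C[C@H]2C(C)(C)C[C@H](O)C[C@]12C | intermediate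
22 | 7α-(tert-butyldimethylsilyloxy)-2α-(triisopropylsilyloxy)-4,4,10β-trimethyl-5α-decalin-9-ol | OC1C[C@H](O[Si](C)(C)C(C)(C)C)C[C@H]2C(C)(C)C[C@H](O[Si](C(C)C)(C(C)C)C(C)C)C[C@]12C | intermediate
23 | 2α-(triisopropylsilyloxy)-4,4,10β-trimethyl-5α-decalin-7α,9-diol | OC1C[C@H](O)C[C@H]2C(C)(C)C[C@H](O[Si](C(C)C)(C(C)C)C(C)C)C[C@]12C | intermediate
24 | 2α-(triisopropylsilyloxy)-4,4,10β-trimethyl-5α-decalin-7,9-dione | O=C1CC(=O)C[C@H]2C(C)(C)C[C@H](O[Si](C(C)C)(C(C)C)C(C)C)C[C@]12C | intermediate
25 | 2α-(triisopropylsilyloxy)-4,4,8,10β-tetramethyl-5α-decalin-7,9-dione | O=C1C(C)C(=O)C[C@H]2C(C)(C)C[C@H](O[Si](C(C)C)(C(C)C)C(C)C)C[C@]12C | intermediate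
26 | 7-methoxy-2α-(triisopropylsilyloxy)-4,4,8,10β-tetramethyl-5α-decal-7-en-9-one | O=C1C(C)=C(OC)C[C@H]2C(C)(C)C[C@H](O[Si](C(C)C)(C(C)C)C(C)C)C[C@]12C | intermediate
27 | (S)-[5-(tert-butyldimethylsilyloxy)-3-methylpentyl]lithium (not isolated) | [Li]CC[C@H](C)CCO[Si](C)(C)C(C)(C)C | intermediate
28 | C9 tertiary lithium alkoxide from 26 and 27 (not isolated; C9 epimers) | [Li]OC1(CC[C@H](C)CCO[Si](C)(C)C(C)(C)C)C(C)=C(OC)C[C@H]2C(C)(C)C[C@H](O[Si](C(C)C)(C(C)C)C(C)C)C[C@]12C | intermediate
29 | (13S)-15-(tert-butyldimethylsilyloxy)-2α-(triisopropylsilyloxy)labd-8-en-7-one | CC1=C(CC[C@H](C)CCO[Si](C)(C)C(C)(C)C)[C@@]2(C)C[C@@H](O[Si](C(C)C)(C(C)C)C(C)C)CC(C)(C)[C@@H]2CC1=O | intermediate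
30 | lithium C7–C8 enolate of the 9α-H labdan-7-one (not isolated) | CC1=C(O[Li])C[C@H]2C(C)(C)C[C@H](O[Si](C(C)C)(C(C)C)C(C)C)C[C@]2(C)[C@H]1CC[C@H](C)CCO[Si](C)(C)C(C)(C)C | intermediate
31 | (13S)-15-(tert-butyldimethylsilyloxy)-2α-(triisopropylsilyloxy)labd-7-en-7-yl triflate | CC1=C(OS(=O)(=O)C(F)(F)F)C[C@H]2C(C)(C)C[C@H](O[Si](C(C)C)(C(C)C)C(C)C)C[C@]2(C)[C@H]1CC[C@H](C)CCO[Si](C)(C)C(C)(C)C | intermediate
32 | (13S)-15-(tert-butyldimethylsilyloxy)-2α-(triisopropylsilyloxy)labd-7-ene | CC1=CC[C@H]2C(C)(C)C[C@H](O[Si](C(C)C)(C(C)C)C(C)C)C[C@]2(C)[C@H]1CC[C@H](C)CCO[Si](C)(C)C(C)(C)C | intermediate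
33 | (13S)-2α-(triisopropylsilyloxy)labd-7-en-15-ol | CC1=CC[C@H]2C(C)(C)C[C@H](O[Si](C(C)C)(C(C)C)C(C)C)C[C@]2(C)[C@H]1CC[C@H](C)CCO | intermediate
34 | bis(2,2,2-trifluoroethyl)phosphonoacetic acid | OC(=O)CP(=O)(OCC(F)(F)F)OCC(F)(F)F | starting material
35 | (13S)-2α-(triisopropylsilyloxy)labd-7-en-15-yl 2-[bis(2,2,2-trifluoroethoxy)phosphoryl]acetate | CC1=CC[C@H]2C(C)(C)C[C@H](O[Si](C(C)C)(C(C)C)C(C)C)C[C@]2(C)[C@H]1CC[C@H](C)CCOC(=O)CP(=O)(OCC(F)(F)F)OCC(F)(F)F | intermediate
36 | 4-(tert-butyldimethylsilyloxy)benzaldehyde | O=Cc1ccc(O[Si](C)(C)C(C)(C)C)cc1 | starting material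
37 | (13S)-2α-(triisopropylsilyloxy)labd-7-en-15-yl (Z)-3-[4-(tert-butyldimethylsilyloxy)phenyl]acrylate | CC1=CC[C@H]2C(C)(C)C[C@H](O[Si](C(C)C)(C(C)C)C(C)C)C[C@]2(C)[C@H]1CC[C@H](C)CCOC(=O)/C=C\c1ccc(O[Si](C)(C)C(C)(C)C)cc1 | intermediate
38 | (13S)-labd-7-ene-2α,15-diol 15-[(Z)-p-coumarate], CNP0301213.1 | CC1=CC[C@H]2C(C)(C)C[C@H](O)C[C@]2(C)[C@H]1CC[C@H](C)CCOC(=O)/C=C\c1ccc(O)cc1 | target

## Step count and risks

Total: 25 steps. Longest linear sequence: 21 steps (6 to 38, steps 5 to 25); fragment 5 takes 4 steps (steps 1 to 4).

**Step 8 (key step).** The most likely failure is loss of chemoselectivity or regio-integrity after the Michael addition: MeLi may attack the ester carbonyl in competition with silicon, or the enolate may equilibrate toward C8 and expel the C7 silanolate before it is allylated. Incomplete anti selectivity at C10 is a smaller concern. Fallback: 14 is isolated by a non-aqueous work-up and allylated under neutral conditions with allyl methyl carbonate and zerovalent palladium (Pd2(dba)3, dppe, THF, 65 °C; Tsuji–Trost-type allylation of a silyl enol ether, in which the methoxide released from the carbonate desilylates 14 and the enolate is captured by the π-allyl complex). This sets out from 14 and returns at 16 without a new compound.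

**Step 13.** Regioselectivity between C2 and C3 may be insufficient, because both alkene carbons are secondary and borane is small. Fallback from 20: dihydroxylation from the α face (OsO4 cat., NMO) gives the 2α,3α-diol ketone F1. Selective silylation of the equatorial C2 hydroxyl (TIPSOTf, 2,6-lutidine) gives the C2 silyl ether F2. The C3 hydroxyl is converted with 1,1'-thiocarbonyldiimidazole into the C3 imidazolylthiocarbonate F3 and removed with Bu3SnH/AIBN (Barton–McCombie deoxygenation) to give the 2α-silyloxy ketone F4. Acid methanolysis of the C7 silyl ether gives the β-hydroxy ketone F5, and IBX oxidation returns to the route at 24.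

**Step 19.** Addition to the C9 carbonyl may be sluggish, since it is flanked by quaternary C10 and the C8 methyl; deprotonation at C6 would then compete. Fallback from 26 and 5: γ-deprotonation of 26 (LDA) and O-triflation (PhNTf2) give the dienyl triflate F6. Iodide 5 is converted with zinc dust and LiCl into the alkylzinc iodide F7. Negishi coupling of F6 with F7 (PdCl2(dppf) cat., THF) gives the dienol ether F8, whose hydrolysis with dilute HCl returns to the route at 29.

**Step 20.** O-Triflation of the hindered tetrasubstituted enolate may be incomplete, with proton return giving the saturated ketone. Fallback from 29: the same lithium–ammonia reduction is quenched with ClP(O)(OEt)2 to give the enol diethyl phosphate F9, which is cleaved with Li, EtNH2 and t-BuOH in THF (dissolving-metal reduction of an enol phosphate). This returns to the route at 32 and skips 31.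

**Step 25.** Z to E isomerisation or ester cleavage may occur during the long fluoride exposure that the secondary triisopropylsilyl ether needs. Fallback from 35: the silyl ether is removed first (HF·pyridine, THF) to give the hydroxy phosphonoacetate F10. Still–Gennari olefination of F10 with 36 gives the Z-coumarate aryl silyl ether F11, the free secondary alcohol being tolerated because the phosphonate is far more acidic. A brief cleavage of the aryl silyl ether (HF·pyridine, pyridine, THF, 0 °C) returns to the route at 38.

## Further compounds

F0 | step 8 | none | none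
F1 | step 13 | 7α-(tert-butyldimethylsilyloxy)-2α,3α-dihydroxy-4,4,10β-trimethyl-5α-decalin-9-one | O=C1C[C@H](O[Si](C)(C)C(C)(C)C)C[C@H]2C(C)(C)[C@H](O)[C@H](O)C[C@]12C
F2 | step 13 | 7α-(tert-butyldimethylsilyloxy)-3α-hydroxy-2α-(triisopropylsilyloxy)-4,4,10β-trimethyl-5α-decalin-9-one | O=C1C[C@H](O[Si](C)(C)C(C)(C)C)C[C@H]2C(C)(C)[C@H](O)[C@H](O[Si](C(C)C)(C(C)C)C(C)C)C[C@]12C
F3 | step 13 | O-(3α-yl) imidazole-1-carbothioate of F2 | O=C1C[C@H](O[Si](C)(C)C(C)(C)C)C[C@H]2C(C)(C)[C@H](OC(=S)n3ccnc3)[C@H](O[Si](C(C)C)(C(C)C)C(C)C)C[C@]12C
F4 | step 13 | 7α-(tert-butyldimethylsilyloxy)-2α-(triisopropylsilyloxy)-4,4,10β-trimethyl-5α-decalin-9-one | O=C1C[C@H](O[Si](C)(C)C(C)(C)C)C[C@H]2C(C)(C)C[C@H](O[Si](C(C)C)(C(C)C)C(C)C)C[C@]12C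
F5 | step 13 | 7α-hydroxy-2α-(triisopropylsilyloxy)-4,4,10β-trimethyl-5α-decalin-9-one | O=C1C[C@H](O)C[C@H]2C(C)(C)C[C@H](O[Si](C(C)C)(C(C)C)C(C)C)C[C@]12C
F6 | step 19 | 7-methoxy-2α-(triisopropylsilyloxy)-4,4,8,10β-tetramethyl-5α-decala-6,8-dien-9-yl triflate | COC1=C[C@H]2C(C)(C)C[C@H](O[Si](C(C)C)(C(C)C)C(C)C)C[C@]2(C)C(OS(=O)(=O)C(F)(F)F)=C1C
F7 | step 19 | (R)-[5-(tert-butyldimethylsilyloxy)-3-methylpentyl]zinc iodide | I[Zn]CC[C@H](C)CCO[Si](C)(C)C(C)(C)C
F8 | step 19 | (13S)-7-methoxy-15-(tert-butyldimethylsilyloxy)-2α-(triisopropylsilyloxy)labda-6,8-diene | COC1=C[C@H]2C(C)(C)C[C@H](O[Si](C(C)C)(C(C)C)C(C)C)C[C@]2(C)C(CC[C@H](C)CCO[Si](C)(C)C(C)(C)C)=C1C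
F9 | step 20 | (13S)-15-(tert-butyldimethylsilyloxy)-2α-(triisopropylsilyloxy)labd-7-en-7-yl diethyl phosphate | CC1=C(OP(=O)(OCC)OCC)C[C@H]2C(C)(C)C[C@H](O[Si](C(C)C)(C(C)C)C(C)C)C[C@]2(C)[C@H]1CC[C@H](C)CCO[Si](C)(C)C(C)(C)C
F10 | step 25 | (13S)-2α-hydroxylabd-7-en-15-yl 2-[bis(2,2,2-trifluoroethoxy)phosphoryl]acetate | CC1=CC[C@H]2C(C)(C)C[C@H](O)C[C@]2(C)[C@H]1CC[C@H](C)CCOC(=O)CP(=O)(OCC(F)(F)F)OCC(F)(F)F
F11 | step 25 | (13S)-2α-hydroxylabd-7-en-15-yl (Z)-3-[4-(tert-butyldimethylsilyloxy)phenyl]acrylate | CC1=CC[C@H]2C(C)(C)C[C@H](O)C[C@]2(C)[C@H]1CC[C@H](C)CCOC(=O)/C=C\c1ccc(O[Si](C)(C)C(C)(C)C)cc1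
A1 | alternative 1 | (13S)-15-(tert-butyldimethylsilyloxy)labda-1,7-diene | CC1=CC[C@H]2C(C)(C)CC=C[C@]2(C)[C@H]1CC[C@H](C)CCO[Si](C)(C)C(C)(C)C
A2 | alternative 1 | triene with C5 allyl and C9 isopropenyl groups on the ring A cyclohexene | C=CC[C@H]1C(C)(C)CC=C[C@]1(C)[C@H](C(C)=C)CC[C@H](C)CCO[Si](C)(C)C(C)(C)C
A3 | alternative 1 | dimedone | CC1(C)CC(=O)CC(=O)C1
A4 | alternative 2 | bicyclic C7 silyl enol ether C11 methyl ester | C[C@H]1C(O[Si](C)(C)C(C)(C)C)=C[C@H]2C(C)(C)C[C@H](O[Si](C)(C)C(C)(C)C)C[C@]2(C)[C@H]1C(=O)OC
A5 | alternative 2 | acyclic silyloxytriene ester | C/C=C(\O[Si](C)(C)C(C)(C)C)/C=C/C(C)(C)C[C@H](O[Si](C)(C)C(C)(C)C)C/C(C)=C/C(=O)OC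
A6 | alternative 3 | 2α-formyloxy-4,4,8,10β-tetramethyl-5α-decal-7-en-9-one | CC1=CC[C@H]2C(C)(C)C[C@H](OC=O)C[C@]2(C)C1=O
A7 | alternative 3 | 6-allyl-6-methylcarvone (allyl trans to isopropenyl) | CC1=CC[C@@H](C(C)=C)[C@](C)(CC=C)C1=O
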